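**Retrosynthetic overview**
- Target 13 (3R) ⇐ 12 by removal of the two ring-A MOM groups.
- Key step: 12 ⇐ aryl prenyl ether 10 by an aromatic Claisen rearrangement. The B ring is dearomatised to cyclohexadienone 11 and re-aromatises, so the prenyl ether is both the 4'-OH protecting group and the source of the 1,1-dimethylallyl group.
- 10 ⇐ keto-aldehyde 9 by an enantioselective NHC crossed benzoin (C3–C4 bond). This forms the pyranone ring, the only ring made, and sets the stereocentre.
- 9 ⇐ phenacyl bromide 6 + salicylaldehyde 8 (ether formation). 8 comes from C2v-symmetric 2,4,6-trihydroxybenzaldehyde 7 by symmetry-breaking bis-protection; 6 comes from resacetophenone 1 and prenyl bromide 2.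

Assumption 1: the sense of induction of the triazolium catalyst in step 5 is not asserted; the enantiomer of the catalyst that gives (R)-10 is chosen by trial.
Assumption 2: compounds 1, 2 and 7 are taken as purchased.

**Step 1**
Reactants: 1 2',4'-dihydroxyacetophenone (resacetophenone); 2 prenyl bromide (1-bromo-3-methylbut-2-ene)
Product: 4 1-[2-methoxy-4-(3-methylbut-2-enyloxy)phenyl]ethanone, via monoprenyl ether 3 (not isolated)
Conditions: K2CO3 (1.1 equiv), 2 (1.05 equiv), DMF, rt; then K2CO3 (2 equiv), MeI (3 equiv), 40 °C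
Reagents that add atoms: iodomethane, CI
Why: Regioselective Williamson etherification, in which the free 4-OH is alkylated first by prenyl bromide and the hydrogen-bonded 2-OH is only then methylated by the small electrophile MeI under forcing conditions, so both ethers are set in one flask.

**Step 2**
Reactants: 4 1-[2-methoxy-4-(3-methylbut-2-enyloxy)phenyl]ethanone
Product: 6 2-bromo-1-[2-methoxy-4-(3-methylbut-2-enyloxy)phenyl]ethanone, via trimethylsilyl enol ether 5 (not isolated)
Conditions: LiHMDS, THF, −78 °C; TMSCl; then NBS, −78 → 0 °C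
Reagents that add atoms: N-bromosuccinimide, O=C1CCC(=O)N1Br; chlorotrimethylsilane, C[Si](C)(C)Cl (silicon stays only in intermediate 5)
Why: Kinetic enolisation and O-silylation followed by electrophilic bromination of the silyl enol ether, which is far more nucleophilic toward NBS at −78 °C than the prenyl alkene or the arene, so only the α-bromoketone forms.

**Step 3**
Reactants: 7 2,4,6-trihydroxybenzaldehyde
Product: 8 2-hydroxy-4,6-bis(methoxymethoxy)benzaldehyde
Conditions: MOMCl (2.2 equiv), i-Pr2NEt, CH2Cl2, 0 °C → rt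
Reagents that add atoms: chloromethyl methyl ether, COCCl
Why: Symmetry-breaking partial O-alkylation (acetal protection): the para-OH and one of the two equivalent ortho-OH groups react, while the remaining ortho-OH is deactivated by hydrogen bonding to the formyl group and stays free.

**Step 4**
Reactants: 6 2-bromo-1-[2-methoxy-4-(3-methylbut-2-enyloxy)phenyl]ethanone; 8 2-hydroxy-4,6-bis(methoxymethoxy)benzaldehyde
Product: 9 2-{2-[2-methoxy-4-(3-methylbut-2-enyloxy)phenyl]-2-oxoethoxy}-4,6-bis(methoxymethoxy)benzaldehyde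
Conditions: K2CO3, DMF, 0 °C → rt
Reagents that add atoms: none
Why: Williamson ether synthesis (SN2 of the phenoxide on the highly reactive α-bromoketone), kept at room temperature so that the keto-aldehyde does not go on to the Rap–Stoermer aldol/benzofuran product.

**Step 5**
Reactants: 9 2-{2-[2-methoxy-4-(3-methylbut-2-enyloxy)phenyl]-2-oxoethoxy}-4,6-bis(methoxymethoxy)benzaldehyde
Product: 10 (3R)-3-hydroxy-3-[2-methoxy-4-(3-methylbut-2-enyloxy)phenyl]-5,7-bis(methoxymethoxy)chroman-4-one
Conditions: cis-2-(pentafluorophenyl)-5a,10b-dihydro-4H,6H-indeno[2,1-b][1,2,4]triazolo[4,3-d][1,4]oxazinium tetrafluoroborate (15 mol%, using the enantiomer that gives the (R)-ketol), Et3N (15 mol%), toluene, rt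
Reagents that add atoms: none
Why: Enantioselective NHC-catalysed intramolecular crossed aldehyde–ketone benzoin reaction, in which the Breslow intermediate of the aldehyde adds 6-exo to the Si face of the aryl ketone (priorities O > CH2OAr > aryl) held in the chiral pocket of the aminoindanol triazolylidene, giving the (R)-configured tertiary α-ketol.

**Step 6 (key step)**
Reactants: 10 (3R)-3-hydroxy-3-[2-methoxy-4-(3-methylbut-2-enyloxy)phenyl]-5,7-bis(methoxymethoxy)chroman-4-one
Product: 12 (3R)-3-hydroxy-3-[4-hydroxy-2-methoxy-5-(2-methylbut-3-en-2-yl)phenyl]-5,7-bis(methoxymethoxy)chroman-4-one, via dearomatised cyclohexadienone 11 (not isolated)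
Conditions: EtOH–H2O 4:1, degassed, sealed tube, 130 °C
Reagents that add atoms: none
Why: Water-accelerated aromatic Claisen rearrangement, a [3,3]-sigmatropic shift that dearomatises the B ring to a 6-(1,1-dimethylallyl)cyclohexa-2,4-dienone and re-aromatises by tautomerisation; it goes to the free ortho carbon para to OMe (C-5') and not to the carbon flanked by two oxygens (C-3'), and C-3 has no α-hydrogen so its configuration is untouched.

**Step 7**
Reactants: 12 (3R)-3-hydroxy-3-[4-hydroxy-2-methoxy-5-(2-methylbut-3-en-2-yl)phenyl]-5,7-bis(methoxymethoxy)chroman-4-one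
Product: 13 (3R)-3,5,7-trihydroxy-3-[4-hydroxy-2-methoxy-5-(2-methylbut-3-en-2-yl)phenyl]chroman-4-one
Conditions: 3 M aq HCl, MeOH, 35 °C, stopped at full conversion
Reagents that add atoms: none
Why: Acid-catalysed acetal methanolysis of the two aryl MOM ethers under dilute, mild conditions, in which ionisation of the tertiary C-3 alcohol is disfavoured by the adjacent carbonyl and the hindered monosubstituted alkene is not protonated.

**Compound list**
1 | 2',4'-dihydroxyacetophenone | CC(=O)c1ccc(O)cc1O | starting material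
2 | prenyl bromide (1-bromo-3-methylbut-2-ene) | CC(C)=CCBr | starting material
3 | 1-[2-hydroxy-4-(3-methylbut-2-enyloxy)phenyl]ethanone | CC(=O)c1ccc(OCC=C(C)C)cc1O | intermediate
4 | 1-[2-methoxy-4-(3-methylbut-2-enyloxy)phenyl]ethanone | CC(=O)c1ccc(OCC=C(C)C)cc1OC | intermediate
5 | {1-[2-methoxy-4-(3-methylbut-2-enyloxy)phenyl]ethenyloxy}trimethylsilane | C=C(O[Si](C)(C)C)c1ccc(OCC=C(C)C)cc1OC | intermediate
6 | 2-bromo-1-[2-methoxy-4-(3-methylbut-2-enyloxy)phenyl]ethanone | O=C(CBr)c1ccc(OCC=C(C)C)cc1OC | intermediate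
7 | 2,4,6-trihydroxybenzaldehyde | O=Cc1c(O)cc(O)cc1O | starting material
8 | 2-hydroxy-4,6-bis(methoxymethoxy)benzaldehyde | COCOc1cc(O)c(C=O)c(OCOC)c1 | intermediate
9 | 2-{2-[2-methoxy-4-(3-methylbut-2-enyloxy)phenyl]-2-oxoethoxy}-4,6-bis(methoxymethoxy)benzaldehyde | COCOc1cc(OCOC)c(C=O)c(OCC(=O)c2ccc(OCC=C(C)C)cc2OC)c1 | intermediate
10 | (3R)-3-hydroxy-3-[2-methoxy-4-(3-methylbut-2-enyloxy)phenyl]-5,7-bis(methoxymethoxy)chroman-4-one | COc1cc(OCC=C(C)C)ccc1[C@@]2(O)COc3cc(OCOC)cc(OCOC)c3C2=O | intermediate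
11 | (3R)-3-hydroxy-3-[6-methoxy-3-(2-methylbut-3-en-2-yl)-4-oxocyclohexa-1,5-dienyl]-5,7-bis(methoxymethoxy)chroman-4-one (both epimers at the ring sp3 carbon) | O=C1C=C(OC)C(=CC1C(C)(C)C=C)[C@@]2(O)COc3cc(OCOC)cc(OCOC)c3C2=O | intermediate
12 | (3R)-3-hydroxy-3-[4-hydroxy-2-methoxy-5-(2-methylbut-3-en-2-yl)phenyl]-5,7-bis(methoxymethoxy)chroman-4-one | C=CC(C)(C)c1cc([C@@]2(O)COc3cc(OCOC)cc(OCOC)c3C2=O)c(OC)cc1O | intermediate
13 | (3R)-3,5,7-trihydroxy-3-[4-hydroxy-2-methoxy-5-(2-methylbut-3-en-2-yl)phenyl]chroman-4-one | C=CC(C)(C)c1cc([C@@]2(O)COc3cc(O)cc(O)c3C2=O)c(OC)cc1O | target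

**Step count**
Total: 7 steps. Longest linear sequence: 6 steps (1 → 4 → 6 → 9 → 10 → 12 → 13; step 3 is the one-step side branch).

**Three steps most likely to fail**

Step 5 (benzoin). The aldehyde is di-ortho-oxygenated and electron-rich, so Breslow-intermediate formation may be slow, and base-mediated aldol closure to a benzofuran or low ee can compete. The fallback sets out from 9 and comes back at 10. Low-valent titanium (TiCl3/Zn–Cu, DME, reflux) couples the aldehyde and ketone of 9 reductively (intramolecular McMurry) to the 3-aryl-5,7-bis(methoxymethoxy)-2H-chromene F1. The conjugated chromene double bond is epoxidised with the enantiopure Mn(salen)Cl catalyst, NaOCl and 4-phenylpyridine N-oxide, which is slow on the isolated prenyl alkene, to the (3R,4S)-3,4-epoxychromane F2; the catalyst enantiomer that gives F2 is found in a two-run screen. Water opens F2 at the phloroglucinol-stabilised C-4 (THF–H2O, PPTS) to the (3R)-chromane-3,4-diol F3 as C-4 epimers. MnO2 in CH2Cl2 then oxidises the benzylic secondary alcohol of F3 to 10.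

Step 6 (Claisen). Risks are attack at C-3' instead of C-5', abnormal-Claisen or cyclised by-products, loss of the prenyl group, and thermal stress on the ketol. The fallback sets out from 4 and comes back at 13. The rearrangement is run on simple ketone 4 (same conditions, or PhNEt2 at 190 °C), the para-acyl aryl prenyl ether for which C-5 selectivity is best behaved, giving 1-[4-hydroxy-2-methoxy-5-(2-methylbut-3-en-2-yl)phenyl]ethanone F4. The phenol is capped (MOMCl, i-Pr2NEt) as the methoxymethyl ether F5, and PhNMe3Br3 in THF at 0 °C gives the α-bromoketone F6. Alkylation of 8 with F6 (K2CO3, DMF) gives the keto-aldehyde F7, and the benzoin cyclisation under step 5 conditions gives the tris-MOM ketol F8. HCl/MeOH as in step 7 then gives 13.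

Step 7 (MOM removal). Acid could dehydrate the tertiary benzylic ketol to the isoflavone, racemise it through a quinone-methide cation, or cyclise the phenol onto the 1,1-dimethylallyl group. The fallback sets out from 7 and comes back at 13, replacing MOM by allyl groups that are removed under neutral Pd(0) conditions. Allyl bromide (2.1 equiv) with K2CO3 in acetone gives 2-hydroxy-4,6-bis(allyloxy)benzaldehyde F9. Alkylation with 6 (K2CO3, DMF) gives the bis-allyl keto-aldehyde F10, and the benzoin under step 5 conditions gives the (3R)-bis-allyl ketol F11. The Claisen under step 6 conditions gives the rearranged phenol F12; unactivated allyl aryl ethers need about 180 °C and should stay in place at 130 °C. Pd(PPh3)4 (5 mol%) with morpholine in THF at rt then removes both allyl groups to give 13; the C-bound 1,1-dimethylallyl group cannot ionise to a π-allyl complex.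

**Further compounds**
F1 | step 5 | 3-[2-methoxy-4-(3-methylbut-2-enyloxy)phenyl]-5,7-bis(methoxymethoxy)-2H-chromene | COc1cc(OCC=C(C)C)ccc1C2=Cc3c(OCOC)cc(OCOC)cc3OC2
F2 | step 5 | (3R,4S)-3,4-epoxy-3-[2-methoxy-4-(3-methylbut-2-enyloxy)phenyl]-5,7-bis(methoxymethoxy)chromane | COc1cc(OCC=C(C)C)ccc1[C@@]2(O3)COc4cc(OCOC)cc(OCOC)c4[C@@H]23
F3 | step 5 | (3R)-3-[2-methoxy-4-(3-methylbut-2-enyloxy)phenyl]-5,7-bis(methoxymethoxy)chromane-3,4-diol (C-4 epimers) | COc1cc(OCC=C(C)C)ccc1[C@@]2(O)COc3cc(OCOC)cc(OCOC)c3C2O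
F4 | step 6 | 1-[4-hydroxy-2-methoxy-5-(2-methylbut-3-en-2-yl)phenyl]ethanone | CC(=O)c1cc(C(C)(C)C=C)c(O)cc1OC
F5 | step 6 | 1-[2-methoxy-4-(methoxymethoxy)-5-(2-methylbut-3-en-2-yl)phenyl]ethanone | CC(=O)c1cc(C(C)(C)C=C)c(OCOC)cc1OC
F6 | step 6 | 2-bromo-1-[2-methoxy-4-(methoxymethoxy)-5-(2-methylbut-3-en-2-yl)phenyl]ethanone | O=C(CBr)c1cc(C(C)(C)C=C)c(OCOC)cc1OC
F7 | step 6 | 2-{2-[2-methoxy-4-(methoxymethoxy)-5-(2-methylbut-3-en-2-yl)phenyl]-2-oxoethoxy}-4,6-bis(methoxymethoxy)benzaldehyde | COCOc1cc(OCOC)c(C=O)c(OCC(=O)c2cc(C(C)(C)C=C)c(OCOC)cc2OC)c1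
F8 | step 6 | (3R)-3-hydroxy-3-[2-methoxy-4-(methoxymethoxy)-5-(2-methylbut-3-en-2-yl)phenyl]-5,7-bis(methoxymethoxy)chroman-4-one | C=CC(C)(C)c1cc([C@@]2(O)COc3cc(OCOC)cc(OCOC)c3C2=O)c(OC)cc1OCOC
F9 | step 7 | 2-hydroxy-4,6-bis(prop-2-enyloxy)benzaldehyde | C=CCOc1cc(O)c(C=O)c(OCC=C)c1
F10 | step 7 | 2-{2-[2-methoxy-4-(3-methylbut-2-enyloxy)phenyl]-2-oxoethoxy}-4,6-bis(prop-2-enyloxy)benzaldehyde | C=CCOc1cc(OCC=C)c(C=O)c(OCC(=O)c2ccc(OCC=C(C)C)cc2OC)c1
F11 | step 7 | (3R)-3-hydroxy-3-[2-methoxy-4-(3-methylbut-2-enyloxy)phenyl]-5,7-bis(prop-2-enyloxy)chroman-4-one | COc1cc(OCC=C(C)C)ccc1[C@@]2(O)COc3cc(OCC=C)cc(OCC=C)c3C2=O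
F12 | step 7 | (3R)-3-hydroxy-3-[4-hydroxy-2-methoxy-5-(2-methylbut-3-en-2-yl)phenyl]-5,7-bis(prop-2-enyloxy)chroman-4-one | C=CC(C)(C)c1cc([C@@]2(O)COc3cc(OCC=C)cc(OCC=C)c3C2=O)c(OC)cc1O
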